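## Structural features

The target 14 is a 4-hydroxybenzoic acid that carries at C3 a five-carbon chain: a benzylic CH2, an E trisubstituted alkene with a methyl branch, and two methylenes that end at C2 of a 1,3,3-trimethyl-7-oxabicyclo[2.2.1]heptane. The bicycle is a cyclohexane ring (C1–C6) spanned by an ether oxygen (O7) between C1, a quaternary carbon with a methyl group, and C4, a CH; C3, between C2 and C4, bears the gem-dimethyl group. All three stereocentres (1R, 2S, 4S) lie in the bicycle, with C1 next to C2. Because the oxygen bridge ties C1 to C4, only two things have to be controlled: the absolute sense of the bicycle and the exo position of the chain at C2 (on the side of O7). Fragile groups are the ortho-allyl phenol (acid closes it to a chroman, oxidants attack it), the trisubstituted alkene (its geometry must not be scrambled) and the strained tertiary ether at C1 (strong acids can ionise it). The real difficulty is C2, a tertiary carbon wedged between the fully substituted carbons C1 and C3 and remote from any group that could help to set it. The key step exploits the fact that the oxolane O7–C1–C6–C5–C4, the methyl on C1, the gem-dimethyl carbon C3 on C4, and C2 with the first chain carbon on C1 together form the skeleton of cis-furanoid linalool oxide. There C2 and the first chain carbon are a vinyl group, C3 is a carbinol carbon, and only the C2–C3 bond is missing.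

## Logic of the disconnections

From 14 the first cut removes nothing from the skeleton. The phenol and the acid are traced back to the aryl silyl ether and the methyl ester of 12 (O–Si bond and ester C–OCH3 bond, with 13 on the way). The reason is that the preceding step uses an organoalane, which tolerates neither acidic proton. The gain is a neutral coupling product that can be purified. The demand is that both masks fall under base alone, because acid would cyclise the ortho-allyl phenol.

12 is cut at two bonds of the alkene: the bond from the alkene CH to the benzylic CH2, and the bond from the fully substituted alkene carbon to its methyl group. This turns the E alkene into a terminal alkyne, 6, and a benzylic chloride, 10, so the geometry reduces to a syn addition followed by a coupling with retention (through 11). The gain is convergence: all stereocentres are in 6 and all aromatic functionality is in 10. The forward step must place the methyl on the inner alkyne carbon only, and the alkenylalane must couple faster than it attacks the ester or the bridging ether.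

10 is simplified by functional-group changes only: C–Cl to C–OH (9), CH2OH to CHO (8), and O–Si to O–H (7). The order is chosen so that the benzylic carbon becomes electrophilic only after the phenol is capped, which avoids quinone methide chemistry. The gain is a commercial arene with the right substitution pattern. The demand is a reduction that spares the ester and does not let the silyl group move to the new benzylic oxygen.

In 6 the C2–C3 ring bond and the bond between the first and second chain carbons are cut together. Cutting C2–C3 leaves an oxolane in which C3 is an oxygen-bearing tertiary carbon and C2 with the first chain carbon is a vinyl group, which is 4; the remaining three chain carbons come from 5. This is the largest simplification in the route: the carbocycle, the bicycle, the C2 stereocentre and the alkyne handle are all removed at once, leaving a terpene oxide. The forward step needs a radical at the tertiary carbon (an anion there would expel the ring oxygen), closure onto the inner vinyl carbon, and a terminating reagent that transfers carbon and no hydrogen.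

4 is cut at the ester bond between the tertiary oxygen and the oxalyl carbon, which gives 3. An oxalate is chosen because a hindered tertiary alcohol accepts it in one acylation and because it does not eliminate on standing, as a tertiary xanthate or halide next to the ring oxygen would. The gain in atoms is small, but the route now rests on a known natural-product skeleton. The demand is only a clean acylation of a tertiary alcohol.

3 is opened at the bond between the ring oxygen and C2 of the oxolane, which leads to the epoxy alcohol 2, and 2 is traced to the diene 1 by removing the epoxide oxygen. The cut is placed there because the tertiary hydroxyl of 1 already stands in a 5-exo relationship to the trisubstituted alkene, and its stereocentre becomes C1 of the bicycle unchanged. The gain is a one-flask entry from a commercial terpene. The demand is face-selective oxidation of the trisubstituted alkene in the presence of the vinyl group, and ring closure with inversion at the secondary epoxide carbon so that the hydroxyisopropyl and vinyl groups end up cis.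

## Other disconnections considered

Alternative 1: The cut is the C1–C2 ring bond of the bicycle, with the oxygen bridge opened as well, so that the carbocycle is built first.
- **Forward step:** SmI2 with HMPA and t-BuOH reduces the methyl ketone of the acyclic keto enoate A2 (methyl (2E,5S)-5-[(tert-butyldimethylsilyl)oxy]-4,4-dimethyl-8-oxonon-2-enoate) to a ketyl. The ketyl adds 6-exo to the enoate β-carbon and gives the hydroxy ester A1 (methyl 2-[(1S,3S,6S)-3-[(tert-butyldimethylsilyl)oxy]-6-hydroxy-2,2,6-trimethylcyclohexyl]acetate).
- **In favour:** ketyl–enoate cyclisation is a well-precedented, polarity-matched reaction; the gem-dimethyl group sits in the tether and should help closure; the acetate arm is a usable handle.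
- **Against:** in A1 the tertiary hydroxyl lies trans to the silyloxy group. The bridge therefore cannot be closed by SN2 displacement at the secondary carbon, which would give the endo-chain diastereomer. It must be closed by ionising the tertiary carbinol and capturing the cation with the secondary oxygen, and that competes with elimination. A2 also needs its own enantioselective synthesis of a carbinol centre next to a quaternary carbon, and after A1 the ester must be extended by two carbons to the alkyne.
- **Comparison:** on mechanism the alternative is the better, since its key step is established chemistry and the chosen one is not. On stereocontrol the two are equal, as both rely on the substrate to set the CH centre. On structure the chosen plan is ahead, because the oxygen bridge is present before the ring closes and the bridgeheads cannot be wrong. On step count the alternative is clearly longer: an acyclic precursor of an estimated six to eight steps plus four or five steps from A1 to the alkyne stage, against three steps to 6.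

Alternative 2: The cut is at C1: the O7–C1 bond and the C1–C6 bond, with a ketone placed at C2.
- **Forward step:** copper bis(hexafluoroacetylacetonate), Cu(hfacac)2, decomposes the diazo ketone A4 (2-diazo-4-methyl-4-[(2S)-oxetan-2-yl]pentan-3-one). The copper carbenoid is captured by the oxetane oxygen, and a [1,2]-shift of the oxetane CH2 in the oxonium ylide expands the four-membered ring to give the bicyclic ketone A3 ((1R,4S)-1,3,3-trimethyl-7-oxabicyclo[2.2.1]heptan-2-one).
- **In favour:** both rings and the quaternary bridgehead form in one step, relief of oxetane strain drives it, and the bridgehead configuration follows from the single stereocentre of A4.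
- **Against:** A3 is a ketone flanked by two fully substituted carbons, so attaching a four-carbon chain at C2 means addition to a very hindered carbonyl. The oxygen must then be removed, and the C2–H bond formed in doing so would come from the open exo face, which puts the chain endo, the wrong way round. The ylide can also divert to C–H insertion or elimination, and A4 needs an enantioenriched oxetane.
- **Comparison:** for the bicyclic core alone the alternative is the equal or the better, because oxonium ylide ring expansion has closer precedent than a bridging radical closure. For C2 and the chain the chosen plan is better, since it makes the C2–C3 bond, the C2 stereocentre and the chain bond in one event. In steps, the alternative needs at least five more operations after A3, with the C2 problem still unsolved.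

Alternative 3: The cut is at the alkene: the bond to the methyl branch and the bond to the benzylic CH2.
- **Forward step:** alkyne 6 undergoes zirconium-catalysed methylalumination, and the alkenylalane is coupled with chloride 10 under Pd(PPh3)4 to give the ester A5 (methyl 4-[(tert-butyldimethylsilyl)oxy]-3-[(2E)-3-methyl-5-[(1R,2S,4S)-1,3,3-trimethyl-7-oxabicyclo[2.2.1]heptan-2-yl]pent-2-en-1-yl]benzoate, the same structure as 12).
- **In favour:** the E geometry follows from syn addition and coupling with retention, two fragments of similar size are joined late, and every operation is established.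
- **Against, as the centre of the plan:** it closes no ring and sets no stereocentre, so it leaves open how the bicycle with its exo chain is made, and it needs 6 however that is done.
- **Comparison:** this is the endgame of the chosen plan (step 7), not a rival to it. As a single step it is more reliable than step 3, and on this point it is the better. On step count the two are equal, because the sequence is already part of the route. On structure it contributes the alkene only; the length and risk of the synthesis are decided by how the bicycle is disconnected, which is why step 3 and not step 7 carries the strategy.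

Key step: step 3

Remarks on the chemistry (assumptions):
- (a) Commercial (R)-(−)-linalool of high enantiomeric purity is used.
- (b) The dioxirane from the D-fructose-derived ketone is taken to give the R configuration at the epoxide CH of 2, as it does with other 2-methylalk-2-enes.
- (c) The structures on both sides of the key step were checked atom by atom. The (2S,5R) oxolane has the vinyl and the oxygenated isopropyl group on the same face and maps onto the (1R,2S,4S) bicycle with the chain exo. No change of constitution or configuration was needed.
- (d) The exo outcome is attributed to the vinyl conformer whose CH2 terminus lies on the side of the ring oxygen, staggered between that oxygen and the methyl group, and not to a strictly eclipsed arrangement.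

Step 1
Reactants: 1 (R)-linalool, (3R)-3,7-dimethylocta-1,6-dien-3-ol
Product: 3 2-[(2S,5R)-5-ethenyl-5-methyloxolan-2-yl]propan-2-ol (cis-furanoid linalool oxide), via 6,7-epoxylinalool 2 (not isolated)
Conditions: 1,2:4,5-di-O-isopropylidene-β-D-erythro-2,3-hexodiulo-2,6-pyranose (0.3 equiv), KHSO5 (Oxone, 1.4 equiv), K2CO3, Bu4NHSO4 (cat.), MeCN/CH2(OMe)2, aq. Na2B4O7 buffer, 0 °C; then camphorsulfonic acid (5 mol %), CH2Cl2, 0 °C
Reagents that add atoms: potassium peroxymonosulfate, [K+].[O-]S(=O)(=O)OO
Why: Shi epoxidation: the chiral dioxirane attacks the electron-rich trisubstituted alkene in preference to the vinyl group and should give the (6R)-epoxide 2 under reagent control, the remote C3 centre of 1 having little influence. Acid then triggers 5-exo-tet opening by the tertiary hydroxyl at the secondary epoxide carbon with inversion (epoxide–alcohol cycloetherification), which sets C2 of the oxolane as S with the hydroxyisopropyl group cis to the vinyl group; the pyranoid product of 6-endo opening is removed by chromatography.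

Step 2
Reactants: 3 2-[(2S,5R)-5-ethenyl-5-methyloxolan-2-yl]propan-2-ol
Product: 4 methyl 2-[(2S,5R)-5-ethenyl-5-methyloxolan-2-yl]propan-2-yl oxalate
Conditions: ClC(O)CO2Me (1.5 equiv), Et3N (2 equiv), DMAP (0.1 equiv), CH2Cl2, 0 °C to rt
Reagents that add atoms: methyl chlorooxoacetate, COC(=O)C(=O)Cl
Why: Acylation of a tertiary alcohol with an acid chloride under nucleophilic catalysis by DMAP; the reactive half-ester chloride of oxalic acid compensates for the hindered carbinol, and no stereocentre is touched.

Step 3
Reactants: 4 methyl 2-[(2S,5R)-5-ethenyl-5-methyloxolan-2-yl]propan-2-yl oxalate; 5 allenyltributylstannane, tributyl(propa-1,2-dien-1-yl)stannane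
Product: 6 (1R,2S,4S)-2-(but-3-yn-1-yl)-1,3,3-trimethyl-7-oxabicyclo[2.2.1]heptane
Conditions: 5 (4 equiv, 0.2 M), 1,1′-azobis(cyclohexane-1-carbonitrile) (0.3 equiv, in portions), PhCF3 (0.05 M in 4), 100 °C; aq. KF work-up
Reagents that add atoms: none
Why: Proposed new method: a tin-hydride-free radical chain is intended, in which Bu3Sn• adds to an oxalate carbonyl of 4 and the adduct fragments to the tertiary C(CH3)2 radical and methyl tributylstannyl oxalate, the radical adds to the ring-bound carbon of the cis vinyl group, and the resulting primary radical adds to the CH2 terminus of 5, whose β-stannyl vinyl radical expels Bu3Sn• (SH2′) to leave the terminal alkyne and carry the chain. The closest known reaction types are the stannane-mediated deoxygenation of tertiary methyl oxalates (Barton–McCombie type), 5-exo radical cyclisation and radical propargyl transfer from allenylstannanes (Keck type), which have not been merged or used to close an oxygen-bridged ring. One ring closes, the six-membered carbocycle C1–C6: counted through the ring oxygen the closure is 5-exo-trig, counted through carbon 6-exo-trig, and it completes the 7-oxabicyclo[2.2.1]heptane. The one new stereocentre, C2, is set by the substrate: the bridgeheads are fixed in 4, and in the closing conformer the CH2 terminus of the vinyl group should lie on the side of the one-atom oxygen bridge, staggered between the ring oxygen and the C1 methyl group, with the small vinyl hydrogen facing the C5–C6 bridge, so that the CH2• and then the chain end up exo. The step needs attack at the inner alkene carbon and not at the terminus (6-endo, to an 8-oxabicyclo[3.2.1]octane); the shorter tether through oxygen, the cis relationship on the oxolane and the two quaternary centres flanking the tether (Thorpe–Ingold effect) should favour the 5-exo mode as in hex-5-enyl radicals. Direct capture of the hindered tertiary radical by 5 is bimolecular and slow, so a moderate stannane concentration should let cyclisation come first, whereas the unhindered primary radical is captured readily. Because no hydride donor is present, neither radical can be reduced and the product alkyne cannot be hydrostannylated; any trans isomer of 4 carried from step 1 cannot bridge and is removed here.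

Step 4
Reactants: 7 methyl 3-formyl-4-hydroxybenzoate
Product: 8 methyl 4-[(tert-butyldimethylsilyl)oxy]-3-formylbenzoate
Conditions: TBSCl (1.2 equiv), imidazole (2.5 equiv), DMF, rt
Reagents that add atoms: tert-butyldimethylsilyl chloride, CC(C)(C)[Si](C)(C)Cl
Why: Imidazole-promoted silylation of a phenol; the silyl ether hides the acidic OH from the organoalane of step 7 and is later lost under the saponification conditions, so it costs no separate deprotection.

Step 5
Reactants: 8 methyl 4-[(tert-butyldimethylsilyl)oxy]-3-formylbenzoate
Product: 9 methyl 4-[(tert-butyldimethylsilyl)oxy]-3-(hydroxymethyl)benzoate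
Conditions: BH3·SMe2 (0.6 equiv), THF, 0 °C; MeOH quench
Reagents that add atoms: none
Why: Chemoselective borane reduction of an aryl aldehyde in the presence of a methyl benzoate; the neutral borate intermediate avoids a free benzylic alkoxide, which could otherwise take over the neighbouring silyl group.

Step 6
Reactants: 9 methyl 4-[(tert-butyldimethylsilyl)oxy]-3-(hydroxymethyl)benzoate
Product: 10 methyl 4-[(tert-butyldimethylsilyl)oxy]-3-(chloromethyl)benzoate
Conditions: PPh3 (1.3 equiv), N-chlorosuccinimide (1.3 equiv), CH2Cl2, 0 °C to rt
Reagents that add atoms: N-chlorosuccinimide, ClN1C(=O)CCC1=O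
Why: Appel-type deoxychlorination of a primary benzylic alcohol under neutral conditions; SN2 displacement of the oxyphosphonium group by chloride leaves the aryl silyl ether and the ester untouched.

Step 7
Reactants: 6 (1R,2S,4S)-2-(but-3-yn-1-yl)-1,3,3-trimethyl-7-oxabicyclo[2.2.1]heptane; 10 methyl 4-[(tert-butyldimethylsilyl)oxy]-3-(chloromethyl)benzoate
Product: 12 methyl 4-[(tert-butyldimethylsilyl)oxy]-3-[(2E)-3-methyl-5-[(1R,2S,4S)-1,3,3-trimethyl-7-oxabicyclo[2.2.1]heptan-2-yl]pent-2-en-1-yl]benzoate, via alkenylalane 11 (not isolated)
Conditions: AlMe3 (3 equiv), Cp2ZrCl2 (0.5 equiv), CH2Cl2, 0 °C to rt; volatiles removed in vacuum; then 10 (1.2 equiv), Pd(PPh3)4 (5 mol %), THF, rt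
Reagents that add atoms: trimethylaluminium, C[Al](C)C
Why: Negishi zirconium-catalysed carboalumination adds CH3 and Al syn across the terminal alkyne with the methyl on the inner carbon, so in 11 the aluminium is cis to the new methyl group. Palladium-catalysed cross-coupling (oxidative addition of the benzylic chloride to zerovalent palladium, transmetallation from aluminium, reductive elimination) replaces Al with retention and so fixes the E alkene; excess AlMe3 is removed first so that the ester of 10 meets only the THF-complexed alkenylalane.

Step 8
Reactants: 12 methyl 4-[(tert-butyldimethylsilyl)oxy]-3-[(2E)-3-methyl-5-[(1R,2S,4S)-1,3,3-trimethyl-7-oxabicyclo[2.2.1]heptan-2-yl]pent-2-en-1-yl]benzoate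
Product: 14 4-hydroxy-3-[(2E)-3-methyl-5-[(1R,2S,4S)-1,3,3-trimethyl-7-oxabicyclo[2.2.1]heptan-2-yl]pent-2-en-1-yl]benzoic acid, via phenol methyl ester 13 (not isolated)
Conditions: LiOH·H2O (10 equiv), THF/MeOH/H2O, rt then 60 °C; 0.5 M HCl to pH 4, 0 °C
Reagents that add atoms: lithium hydroxide, [Li+].[OH-]
Why: Hydroxide first cleaves the aryl silyl ether (an aryloxide leaves silicon easily) to give 13 and then saponifies the methyl ester by acyl substitution; heating is needed because the para-phenoxide deactivates the ester. Cold dilute acid to pH 4 frees the acid without cyclising the ortho-allyl phenol to a chroman, and no stereocentre or the alkene is affected by base.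

Compound list

1 | (R)-linalool, (3R)-3,7-dimethylocta-1,6-dien-3-ol | CC(C)=CCC[C@@](C)(O)C=C | starting material
2 | (3R)-5-[(2R)-3,3-dimethyloxiran-2-yl]-3-methylpent-1-en-3-ol (6,7-epoxylinalool) | CC1(C)O[C@@H]1CC[C@@](C)(O)C=C | intermediate (not isolated)
3 | 2-[(2S,5R)-5-ethenyl-5-methyloxolan-2-yl]propan-2-ol | C=C[C@@]1(C)CC[C@H](O1)C(C)(C)O | intermediate
4 | methyl 2-[(2S,5R)-5-ethenyl-5-methyloxolan-2-yl]propan-2-yl oxalate | C=C[C@@]1(C)CC[C@H](O1)C(C)(C)OC(=O)C(=O)OC | intermediate
5 | allenyltributylstannane, tributyl(propa-1,2-dien-1-yl)stannane | C=C=C[Sn](CCCC)(CCCC)CCCC | starting material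
6 | (1R,2S,4S)-2-(but-3-yn-1-yl)-1,3,3-trimethyl-7-oxabicyclo[2.2.1]heptane | C#CCC[C@H]1C(C)(C)[C@@H]2CC[C@@]1(C)O2 | intermediate
7 | methyl 3-formyl-4-hydroxybenzoate | COC(=O)c1ccc(O)c(C=O)c1 | starting material
8 | methyl 4-[(tert-butyldimethylsilyl)oxy]-3-formylbenzoate | COC(=O)c1ccc(O[Si](C)(C)C(C)(C)C)c(C=O)c1 | intermediate
9 | methyl 4-[(tert-butyldimethylsilyl)oxy]-3-(hydroxymethyl)benzoate | COC(=O)c1ccc(O[Si](C)(C)C(C)(C)C)c(CO)c1 | intermediate
10 | methyl 4-[(tert-butyldimethylsilyl)oxy]-3-(chloromethyl)benzoate | COC(=O)c1ccc(O[Si](C)(C)C(C)(C)C)c(CCl)c1 | intermediate
11 | dimethyl[(1E)-2-methyl-4-[(1R,2S,4S)-1,3,3-trimethyl-7-oxabicyclo[2.2.1]heptan-2-yl]but-1-en-1-yl]alumane | C[Al](C)/C=C(\C)CC[C@H]1C(C)(C)[C@@H]2CC[C@@]1(C)O2 | intermediate (not isolated)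
12 | methyl 4-[(tert-butyldimethylsilyl)oxy]-3-[(2E)-3-methyl-5-[(1R,2S,4S)-1,3,3-trimethyl-7-oxabicyclo[2.2.1]heptan-2-yl]pent-2-en-1-yl]benzoate | COC(=O)c1ccc(O[Si](C)(C)C(C)(C)C)c(C/C=C(\C)CC[C@H]2C(C)(C)[C@@H]3CC[C@@]2(C)O3)c1 | intermediate
13 | methyl 4-hydroxy-3-[(2E)-3-methyl-5-[(1R,2S,4S)-1,3,3-trimethyl-7-oxabicyclo[2.2.1]heptan-2-yl]pent-2-en-1-yl]benzoate | COC(=O)c1ccc(O)c(C/C=C(\C)CC[C@H]2C(C)(C)[C@@H]3CC[C@@]2(C)O3)c1 | intermediate (not isolated)
14 | 4-hydroxy-3-[(2E)-3-methyl-5-[(1R,2S,4S)-1,3,3-trimethyl-7-oxabicyclo[2.2.1]heptan-2-yl]pent-2-en-1-yl]benzoic acid | C/C(=C\Cc1cc(C(=O)O)ccc1O)CC[C@H]1C(C)(C)[C@@H]2CC[C@@]1(C)O2 | target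

Total step count: 8 steps. Longest linear sequence: 5 steps (steps 1, 2, 3, 7, 8, from 1 to 14); the arene branch (steps 4, 5, 6, then 7, 8) is equally long.

Steps least certain to work

Step 3 (key step; the only step with the label "Proposed new method:").
- **What may go wrong:**
  - (a) The chain may fail to propagate, because addition of a stannyl radical to an oxalate carbonyl is slow and reversible and has so far been driven by a hydride donor.
  - (b) Ring closure onto an unactivated alkene, at a carbon next to a quaternary centre, may be slower than direct capture of the tertiary radical. It may also go 6-endo, since that path gives a less strained bicycle and a secondary radical.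
  - (c) The cyclised primary radical may re-open before the slow bimolecular transfer, either back across C2–C3 or across C1–C2, with relief of strain, to an α-alkoxy radical.
  - (d) Stannyl radicals may isomerise the allenylstannane to its propargyl isomer, which would transfer an allenyl group.
- **Fallback (known reaction types; sets out from 3, returns at 6):** 3 would be cross-metathesised with methyl acrylate under (H2IMes)Cl2Ru(=CH-C6H4-2-O-i-Pr), the second-generation Hoveyda–Grubbs catalyst, in CH2Cl2 at 40 °C to give methyl (2E)-3-[(2R,5S)-5-(2-hydroxypropan-2-yl)-2-methyloxolan-2-yl]prop-2-enoate F1. Acylation as in step 2 would give methyl 2-[(2S,5R)-5-[(1E)-3-methoxy-3-oxoprop-1-en-1-yl]-5-methyloxolan-2-yl]propan-2-yl oxalate F2. Reductive radical cyclisation (Bu3SnH, AIBN, toluene, 110 °C, slow addition) would follow: the tertiary radical now closes by a polarity-matched 5-exo conjugate addition, and the stabilised α-ester radical, which has no reason to re-open, takes hydrogen from the stannane to give methyl 2-[(1R,2S,4S)-1,3,3-trimethyl-7-oxabicyclo[2.2.1]heptan-2-yl]acetate F3. LiAlH4 reduction to 2-[(1R,2S,4S)-1,3,3-trimethyl-7-oxabicyclo[2.2.1]heptan-2-yl]ethan-1-ol F4, iodination (I2, PPh3, imidazole) to (1R,2S,4S)-2-(2-iodoethyl)-1,3,3-trimethyl-7-oxabicyclo[2.2.1]heptane F5, and displacement with lithium acetylide–ethylenediamine complex in DMSO would return to 6. The alkyne carbons are then introduced by ionic chemistry and the radical step ends with ordinary hydrogen transfer.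

Step 7.
- **What may go wrong:** coordination of the bridging ether to aluminium or zirconium may make methylalumination slow or less regioselective; residual organoalane may attack the methyl ester; the Lewis-acidic aluminium chloride formed may ionise the ortho-silyloxy benzylic chloride, leading to self-condensation.
- **Fallback (sets out from 6 and 10, returns at 12):** the polarity is reversed. Methylalumination of 6 as before, then iodinolysis of 11 (I2, THF, −30 °C), would give (1R,2S,4S)-2-[(3E)-4-iodo-3-methylbut-3-en-1-yl]-1,3,3-trimethyl-7-oxabicyclo[2.2.1]heptane F6, which can be purified. Zinc dust with LiCl in THF would insert into the C–Cl bond of 10 to give {[2-[(tert-butyldimethylsilyl)oxy]-5-(methoxycarbonyl)phenyl]methyl}zinc chloride F7. Negishi coupling of F6 with F7 under Pd(PPh3)4 would give 12, with no organoalane ever in contact with the ester.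

Step 1.
- **What may go wrong:** incomplete facial selectivity of the dioxirane at a 2-methylalk-2-ene terminus, which leads to the trans oxide; competing 6-endo opening to pyranoid oxides; loss of the ketone catalyst by Baeyer–Villiger oxidation if the pH drifts.
- **Fallback (sets out from 1, returns at 3):** reagent control is given up in favour of separation. 3-Chloroperoxybenzoic acid in CH2Cl2 followed by catalytic acid would give 2 together with its epimer (3R)-5-[(2S)-3,3-dimethyloxiran-2-yl]-3-methylpent-1-en-3-ol F8. Both close in the flask, to 3 and to 2-[(2R,5R)-5-ethenyl-5-methyloxolan-2-yl]propan-2-ol F9. Acetylation (Ac2O, Et3N, DMAP) would give 2-[(2S,5R)-5-ethenyl-5-methyloxolan-2-yl]propan-2-yl acetate F10 and 2-[(2R,5R)-5-ethenyl-5-methyloxolan-2-yl]propan-2-yl acetate F11, which are expected to be separable by chromatography. LiAlH4 cleavage of F10 returns to 3, at the cost of the material that goes to the trans series.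

Step 5.
- **What may go wrong:** migration of the silyl group from the phenolic to the benzylic oxygen if any alkoxide forms, favoured here because the ester makes the aryloxide a good leaving group; over-reduction of the ester by excess borane.
- **Fallback (sets out from 7, returns at 10):** the order of operations is changed. NaBH4 in MeOH would reduce the unprotected hydroxy aldehyde to methyl 4-hydroxy-3-(hydroxymethyl)benzoate F12, concentrated aqueous HCl would convert the benzylic alcohol selectively to methyl 3-(chloromethyl)-4-hydroxybenzoate F13, and silylation of the phenol with TBSOTf and 2,6-lutidine at −78 °C would give 10. No silyl ether is then present when the benzylic oxygen is generated.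

Step 8.
- **What may go wrong:** the ester para to a phenoxide is saponified slowly and may need forcing conditions, under which the alkene could migrate; acidification may start chroman formation.
- **Fallback (sets out from 12, returns at 14):** the two masks are removed separately and the ester is cleaved at the other bond. Bu4NF buffered with acetic acid in THF would give 13, now isolated. LiI in pyridine at reflux would then cleave the O–CH3 bond by SN2 dealkylation, which is indifferent to the deactivated carbonyl, and mild acidification would give 14 (no new compound; F0).

Further compounds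

F1 | step 3 | methyl (2E)-3-[(2R,5S)-5-(2-hydroxypropan-2-yl)-2-methyloxolan-2-yl]prop-2-enoate | COC(=O)/C=C/[C@@]1(C)CC[C@H](O1)C(C)(C)O
F2 | step 3 | methyl 2-[(2S,5R)-5-[(1E)-3-methoxy-3-oxoprop-1-en-1-yl]-5-methyloxolan-2-yl]propan-2-yl oxalate | COC(=O)/C=C/[C@@]1(C)CC[C@H](O1)C(C)(C)OC(=O)C(=O)OC
F3 | step 3 | methyl 2-[(1R,2S,4S)-1,3,3-trimethyl-7-oxabicyclo[2.2.1]heptan-2-yl]acetate | COC(=O)C[C@H]1C(C)(C)[C@@H]2CC[C@@]1(C)O2
F4 | step 3 | 2-[(1R,2S,4S)-1,3,3-trimethyl-7-oxabicyclo[2.2.1]heptan-2-yl]ethan-1-ol | OCC[C@H]1C(C)(C)[C@@H]2CC[C@@]1(C)O2
F5 | step 3 | (1R,2S,4S)-2-(2-iodoethyl)-1,3,3-trimethyl-7-oxabicyclo[2.2.1]heptane | ICC[C@H]1C(C)(C)[C@@H]2CC[C@@]1(C)O2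
F6 | step 7 | (1R,2S,4S)-2-[(3E)-4-iodo-3-methylbut-3-en-1-yl]-1,3,3-trimethyl-7-oxabicyclo[2.2.1]heptane | I/C=C(\C)CC[C@H]1C(C)(C)[C@@H]2CC[C@@]1(C)O2
F7 | step 7 | {[2-[(tert-butyldimethylsilyl)oxy]-5-(methoxycarbonyl)phenyl]methyl}zinc chloride | COC(=O)c1ccc(O[Si](C)(C)C(C)(C)C)c(C[Zn]Cl)c1
F8 | step 1 | (3R)-5-[(2S)-3,3-dimethyloxiran-2-yl]-3-methylpent-1-en-3-ol | CC1(C)O[C@H]1CC[C@@](C)(O)C=C
F9 | step 1 | 2-[(2R,5R)-5-ethenyl-5-methyloxolan-2-yl]propan-2-ol | C=C[C@@]1(C)CC[C@@H](O1)C(C)(C)O
F10 | step 1 | 2-[(2S,5R)-5-ethenyl-5-methyloxolan-2-yl]propan-2-yl acetate | C=C[C@@]1(C)CC[C@H](O1)C(C)(C)OC(C)=O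
F11 | step 1 | 2-[(2R,5R)-5-ethenyl-5-methyloxolan-2-yl]propan-2-yl acetate | C=C[C@@]1(C)CC[C@@H](O1)C(C)(C)OC(C)=O
F12 | step 5 | methyl 4-hydroxy-3-(hydroxymethyl)benzoate | COC(=O)c1ccc(O)c(CO)c1
F13 | step 5 | methyl 3-(chloromethyl)-4-hydroxybenzoate | COC(=O)c1ccc(O)c(CCl)c1
F0 | step 8 | none | none
A1 | alternative 1 | methyl 2-[(1S,3S,6S)-3-[(tert-butyldimethylsilyl)oxy]-6-hydroxy-2,2,6-trimethylcyclohexyl]acetate | COC(=O)C[C@H]1C(C)(C)[C@@H](O[Si](C)(C)C(C)(C)C)CC[C@]1(C)O
A2 | alternative 1 | methyl (2E,5S)-5-[(tert-butyldimethylsilyl)oxy]-4,4-dimethyl-8-oxonon-2-enoate | COC(=O)/C=C/C(C)(C)[C@@H](O[Si](C)(C)C(C)(C)C)CCC(C)=O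
A3 | alternative 2 | (1R,4S)-1,3,3-trimethyl-7-oxabicyclo[2.2.1]heptan-2-one | O=C1C(C)(C)[C@@H]2CC[C@@]1(C)O2
A4 | alternative 2 | 2-diazo-4-methyl-4-[(2S)-oxetan-2-yl]pentan-3-one | CC(=[N+]=[N-])C(=O)C(C)(C)[C@@H]1CCO1
A5 | alternative 3 | methyl 4-[(tert-butyldimethylsilyl)oxy]-3-[(2E)-3-methyl-5-[(1R,2S,4S)-1,3,3-trimethyl-7-oxabicyclo[2.2.1]heptan-2-yl]pent-2-en-1-yl]benzoate | COC(=O)c1ccc(O[Si](C)(C)C(C)(C)C)c(C/C=C(\C)CC[C@H]2C(C)(C)[C@@H]3CC[C@@]2(C)O3)c1
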